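Assumption: labdane carbons are numbered C1–C20 and caryophyllene carbons C1′–C15′ (C14′ is the methyl on C4′, C15′ the exocyclic CH2), and (−)-8-phenylmenthol is accepted as a purchasable auxiliary that is recovered in step 9.

**Retrosynthetic overview**
1. Target ⇒ adduct with C19 as CH2OH and C14′ as CHO (both oxidised to CO2H last) ⇒ Diels–Alder disconnection of the cyclohexene (bonds C12–C4′ and C15–C5′) into trans-communol (diene) and ring-trans β-caryophyllen-14′-al (dienophile).
2. Dienophile ⇐ (−)-β-caryophyllene, with the four- and nine-membered rings bought intact, by geometry-retaining allylic metalation, borylation and oxidation of the C14′ methyl.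
3. Key disconnection, C4–C5 of the labdane: oxidative radical bicyclisation of an acyclic 8-phenylmenthyl β-keto ester tetraene, in which the oxidised enolate carbon C4 acts as an electrophilic, enolonium-type α-carbon toward the nucleophilic alkene carbon C5.
4. Tetraene ⇐ β-keto ester dianion + C15 allylic bromide ⇐ geranyl bromide + 3-methyl-3-sulfolene (masked E-diene), then SeO2 oxidation and SO2 extrusion.
5. Ring order: decalin ring A then ring B in one step (setting C4, C5, C9, C10 and the C8 exocyclic alkene), cyclohexene last; cyclobutane and cyclononene come from the chiral pool.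

**Route**

Step 1
Reactants: 1 geranyl bromide; 2 3-methyl-3-sulfolene
Product: 4 2-geranyl-3-methyl-3-sulfolene (racemic), via 2-lithio-3-methyl-3-sulfolene 3 (not isolated)
Conditions: LiN(SiMe3)2 added to 1 + 2, THF/DMPU, −78 °C
Reagents that add atoms: none
Why: Sulfone α-alkylation: C2 of the sulfolene (α to sulfur, allylic, methyl on the central carbon of the allyl anion) is deprotonated and alkylated by the allylic bromide in an SN2 reaction before the anion can ring-open, so the sulfolene acts as a masked (E)-2-methylbuta-1,3-dienyl anion, and the new stereocentre is racemic and is erased in step 3.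

Step 2
Reactants: 4 2-geranyl-3-methyl-3-sulfolene
Product: 5 2-[(2E,6E)-8-hydroxy-3,7-dimethylocta-2,6-dienyl]-3-methyl-3-sulfolene (racemic)
Conditions: SeO2 (0.3 equiv), t-BuOOH, salicylic acid (cat.), CH2Cl2, 0 °C → rt
Reagents that add atoms: tert-butyl hydroperoxide CC(C)(C)OO (oxygen delivered through selenium dioxide O=[Se]=O)
Why: Riley allylic oxidation (ene reaction then [2,3]-shift) picks the most electron-rich terminal trisubstituted alkene and its E-methyl group, as in the 8-hydroxylation of geranyl derivatives, while the sulfone-deactivated ring alkene and the internal alkene are left alone.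

Step 3
Reactants: 5 hydroxy sulfolene
Product: 6 (2E,6E,9E)-2,6,10-trimethyldodeca-2,6,9,11-tetraen-1-ol
Conditions: pyridine (2 equiv), toluene, 110 °C
Reagents that add atoms: none
Why: Thermal cheletropic extrusion of SO2 from a 2-substituted 3-sulfolene is concerted and disrotatory with the 2-substituent turning outward, so only the (E)-1-alkyl-2-methyl diene is formed.

Step 4
Reactants: 6 tetraenol
Product: 7 (2E,6E,9E)-1-bromo-2,6,10-trimethyldodeca-2,6,9,11-tetraene
Conditions: CBr4, PPh3, CH2Cl2, −20 °C
Reagents that add atoms: carbon tetrabromide BrC(Br)(Br)Br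
Why: Appel bromination converts the primary allylic alcohol to the bromide under neutral conditions, without allylic transposition and without acid that could touch the diene.

Step 5
Reactants: 8 (−)-8-phenylmenthol; 9 methyl 2-methyl-3-oxobutanoate
Product: 10 (−)-8-phenylmenthyl 2-methyl-3-oxobutanoate (α-epimers)
Conditions: DMAP (0.3 equiv), toluene, reflux, 4 Å MS (−MeOH)
Reagents that add atoms: none
Why: DMAP-catalysed transesterification of an enolisable β-keto ester proceeds through the acylketene and is driven by removal of methanol, leaving the three stereocentres of the auxiliary untouched.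

Step 6
Reactants: 10 auxiliary β-keto ester; 7 allylic bromide
Product: 12 (−)-8-phenylmenthyl (6E,10E,13E)-2,6,10,14-tetramethyl-3-oxohexadeca-6,10,13,15-tetraenoate, via sodium lithium dienolate 11 (not isolated)
Conditions: NaH, THF, 0 °C; n-BuLi, 0 °C; then 7, −78 → 0 °C
Reagents that add atoms: none
Why: Weiler dianion alkylation: the more basic terminal (γ) carbanion of the β-keto ester dianion displaces the allylic bromide by direct SN2 attack, so the three E-alkenes are carried over unchanged and the α-stereocentre (epimeric) is irrelevant because it becomes planar in step 7.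

Step 7
Reactants: 12 tetraenyl β-keto ester
Product: 13 (−)-8-phenylmenthyl 3-oxolabda-8(17),12E,14-trien-19-oate (4β-ester, 5α-H, 9α-H, 10β-CH3)
Conditions: Mn(OAc)3·2H2O (2.2 equiv), Cu(OAc)2·H2O (1 equiv), degassed AcOH (0.02 M), 25 °C
Reagents that add atoms: none
Why: Oxidative free-radical bicyclisation: one-electron oxidation of the trivalent-manganese enolate turns C4 from a nucleophilic into an electrophilic α-carbon (an enolonium-type radical) that bonds to the nucleophilic alkene carbon C5 (6-endo), the tertiary C10 radical closes ring B onto C9 through the chair–chair array fixed by the two E-alkenes (5α-H, 9α-H, 10β-CH3), divalent copper oxidises the C8 radical to the exocyclic alkene, and the phenyl ring of the auxiliary stacks over one face of the planar C4 radical so that the ester ends up axial (4β) in the natural series, as in the 8-phenylmenthyl route to O-methylpodocarpate.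

Step 8
Reactants: 13 bicyclic keto ester
Product: 15 (−)-8-phenylmenthyl trans-communate, via C3 tosylhydrazone 14 (not isolated)
Conditions: TsNHNH2, MeOH, 60 °C; evaporate; catecholborane, CHCl3, 0 °C; then NaOAc·3H2O, 60 °C
Reagents that add atoms: none
Why: Reductive deoxygenation of a tosylhydrazone (Caglioti reduction in the catecholborane variant) hydroborates the C=N bond and then loses sulfinate and N2 to leave CH2 at C3 under near-neutral conditions that spare the diene, the exocyclic alkene and the hindered ester, with no stereocentre involved.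

Step 9
Reactants: 15 auxiliary ester of trans-communic acid
Product: 16 trans-communol (labda-8(17),12E,14-trien-19-ol)
Conditions: LiAlH4, THF, 0 °C → reflux
Reagents that add atoms: none
Why: Hydride reduction is the reliable way to cleave the axial neopentyl ester, giving the C19 alcohol and returning the auxiliary, while the isolated alkenes and the diene are inert to LiAlH4.

Step 10
Reactants: 17 (−)-β-caryophyllene
Product: 20 14′-hydroxy-β-caryophyllene (ring-trans alkene kept; formally 4′Z), via caryophyllen-14′-ylpotassium 18 (not isolated), via dimethyl caryophyllen-14′-ylboronate 19 (not isolated)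
Conditions: n-BuLi, KOt-Bu, THF, −75 → −50 °C; B(OMe)3, −75 °C; then H2O2, aq NaOH, 0 °C
Reagents that add atoms: hydrogen peroxide OO
Why: Superbase allylic metalation–borylation–oxidation (as for α-pinene to myrtenol): the methyl group is deprotonated faster than allylic CH2 or CH, the allylpotassium keeps the C4′–C5′ geometry at low temperature because C6′ cis to C14′ is already the favoured endo form, boron takes the unsubstituted terminus, and C–B to C–O oxidation does not disturb the ring-trans alkene.

Step 11
Reactants: 20 14′-hydroxy-β-caryophyllene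
Product: 21 β-caryophyllen-14′-al (ring-trans enal)
Conditions: Dess–Martin periodinane, NaHCO3, CH2Cl2, 0 °C
Reagents that add atoms: none
Why: Buffered Dess–Martin oxidation of the allylic alcohol gives the enal without acid, base or nucleophile that could isomerise the strained trans alkene or trigger transannular cyclisation.

Step 12
Reactants: 16 trans-communol; 21 β-caryophyllen-14′-al
Product: 23 Diels–Alder hydroxy aldehyde (target skeleton with C19 as CH2OH and C14′ as CHO), via chloro(methyl)aluminium alkoxide 22 (not isolated)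
Conditions: Me2AlCl (2.2 equiv), CH2Cl2, −78 → −20 °C
Reagents that add atoms: none
Why: Lewis-acid-promoted Diels–Alder reaction: the Me2AlCl-activated, strained trans-cyclononene enal reacts with the s-cis (E)-1-alkyl-2-methyl diene with ortho regiochemistry (C15 to the β-carbon C5′, C12 to C4′), the diene adds to the exposed outer face of the trans alkene (the face that is epoxidised in caryophyllene oxide), the E-alkene fixes H-5′ trans to the formyl group, and the formyl-endo transition state places the C11 side chain cis to CHO.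

Step 13
Reactants: 23 hydroxy aldehyde
Product: 25 target diacid CNP0330729.1, via dialdehyde 24 (not isolated)
Conditions: Dess–Martin periodinane, NaHCO3, CH2Cl2, 0 °C → rt; then t-BuOH/H2O, 2-methyl-2-butene, NaH2PO4, NaClO2, rt
Reagents that add atoms: sodium chlorite [Na+].[O-]Cl=O
Why: Dess–Martin oxidation of the neopentyl C19 alcohol followed in the same flask by Pinnick oxidation converts both hindered aldehydes to acids, the two α-carbons being quaternary so nothing can epimerise and the scavenger protecting the three alkenes from hypochlorite.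

**Compound list**
1 | geranyl bromide | CC(C)=CCC/C(C)=C/CBr | starting material
2 | 3-methyl-3-sulfolene | CC1=CCS(=O)(=O)C1 | starting material
3 | 2-lithio-3-methyl-3-sulfolene | [Li]C1C(C)=CCS1(=O)=O | intermediate
4 | 2-geranyl-3-methyl-3-sulfolene (racemic) | CC(C)=CCC/C(C)=C/CC1C(C)=CCS1(=O)=O | intermediate
5 | 2-[(2E,6E)-8-hydroxy-3,7-dimethylocta-2,6-dienyl]-3-methyl-3-sulfolene (racemic) | OC/C(C)=C/CC/C(C)=C/CC1C(C)=CCS1(=O)=O | intermediate
6 | (2E,6E,9E)-2,6,10-trimethyldodeca-2,6,9,11-tetraen-1-ol | OC/C(C)=C/CC/C(C)=C/C/C=C(C)/C=C | intermediate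
7 | (2E,6E,9E)-1-bromo-2,6,10-trimethyldodeca-2,6,9,11-tetraene | BrC/C(C)=C/CC/C(C)=C/C/C=C(C)/C=C | intermediate
8 | (−)-8-phenylmenthol, (1R,2S,5R) | O[C@@H]1C[C@H](C)CC[C@H]1C(C)(C)c1ccccc1 | starting material
9 | methyl 2-methyl-3-oxobutanoate | CC(=O)C(C)C(=O)OC | starting material
10 | (−)-8-phenylmenthyl 2-methyl-3-oxobutanoate (α-epimers) | CC(=O)C(C)C(=O)O[C@@H]1C[C@H](C)CC[C@H]1C(C)(C)c1ccccc1 | intermediate
11 | sodium lithium dienolate of 10 | [Na+].[Li+].C=C([O-])C(C)=C([O-])O[C@@H]1C[C@H](C)CC[C@H]1C(C)(C)c1ccccc1 | intermediate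
12 | (−)-8-phenylmenthyl (6E,10E,13E)-2,6,10,14-tetramethyl-3-oxohexadeca-6,10,13,15-tetraenoate (α-epimers) | C=C/C(C)=C/C/C=C(C)/CC/C=C(C)/CCC(=O)C(C)C(=O)O[C@@H]1C[C@H](C)CC[C@H]1C(C)(C)c1ccccc1 | intermediate
13 | (−)-8-phenylmenthyl 3-oxolabda-8(17),12E,14-trien-19-oate | C=C/C(C)=C/C[C@H]1C(=C)CC[C@@H]2[C@]1(C)CCC(=O)[C@]2(C)C(=O)O[C@@H]1C[C@H](C)CC[C@H]1C(C)(C)c1ccccc1 | intermediate
14 | C3 tosylhydrazone of 13 | C=C/C(C)=C/C[C@H]1C(=C)CC[C@@H]2[C@]1(C)CCC(=NNS(=O)(=O)c1ccc(C)cc1)[C@]2(C)C(=O)O[C@@H]1C[C@H](C)CC[C@H]1C(C)(C)c1ccccc1 | intermediate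
15 | (−)-8-phenylmenthyl trans-communate | C=C/C(C)=C/C[C@H]1C(=C)CC[C@@H]2[C@]1(C)CCC[C@]2(C)C(=O)O[C@@H]1C[C@H](C)CC[C@H]1C(C)(C)c1ccccc1 | intermediate
16 | trans-communol | C=C/C(C)=C/C[C@H]1C(=C)CC[C@@H]2[C@]1(C)CCC[C@]2(C)CO | intermediate
17 | (−)-β-caryophyllene, (1′R,4′E,9′S) | C=C1CC/C=C(\C)CC[C@@H]2[C@@H]1CC2(C)C | starting material
18 | caryophyllen-14′-ylpotassium | C=C1CC/C=C(\C[K])CC[C@@H]2[C@@H]1CC2(C)C | intermediate
19 | dimethyl caryophyllen-14′-ylboronate | C=C1CC/C=C(\CB(OC)OC)CC[C@@H]2[C@@H]1CC2(C)C | intermediate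
20 | 14′-hydroxy-β-caryophyllene (ring-trans) | C=C1CC/C=C(\CO)CC[C@@H]2[C@@H]1CC2(C)C | intermediate
21 | β-caryophyllen-14′-al (ring-trans) | C=C1CC/C=C(\C=O)CC[C@@H]2[C@@H]1CC2(C)C | intermediate
22 | chloro(methyl)aluminium alkoxide of 16 | C=C/C(C)=C/C[C@H]1C(=C)CC[C@@H]2[C@]1(C)CCC[C@]2(C)CO[Al](C)Cl | intermediate
23 | Diels–Alder hydroxy aldehyde (C19 CH2OH, C14′ CHO) | C=C1CC[C@H]2CC=C(C)[C@@H](C[C@H]3C(=C)CC[C@@H]4[C@]3(C)CCC[C@]4(C)CO)[C@]2(C=O)CC[C@@H]2[C@@H]1CC2(C)C | intermediate
24 | dialdehyde (C19 CHO, C14′ CHO) | C=C1CC[C@H]2CC=C(C)[C@@H](C[C@H]3C(=C)CC[C@@H]4[C@]3(C)CCC[C@]4(C)C=O)[C@]2(C=O)CC[C@@H]2[C@@H]1CC2(C)C | intermediate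
25 | CNP0330729.1 | C=C1CC[C@H]2CC=C(C)[C@@H](C[C@H]3C(=C)CC[C@@H]4[C@]3(C)CCC[C@]4(C)C(=O)O)[C@]2(C(=O)O)CC[C@@H]2[C@@H]1CC2(C)C | target

**Step count and risks**

Total step count: 13. Longest linear sequence: 10 steps (1–4, 6–9, 12, 13).

Step 7 (oxidative bicyclisation) is the most exposed step. The free diene may trap radicals, endocyclic alkene isomers may form, and the facial control by the auxiliary may be lower than in the podocarpate model. The fallback takes the diene out of the radical step. It sets out from 12, which is treated with liquid SO2 and hydroquinone in CH2Cl2 at room temperature to give the sulfolene-masked keto ester F1 as a mixture of epimers at the sulfolene carbon. F1 is cyclised with Mn(OAc)3·2H2O and Cu(OAc)2·H2O in AcOH to the bicyclic sulfolene F2. Heating F2 in toluene with pyridine at 110 °C extrudes SO2 and comes back to the route at 13.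

Step 10 (allylic metalation) may deprotonate C7′ next to the exocyclic alkene in competition with C14′, or the allylpotassium may relax to the ring-cis form. The fallback sets out from 17 and accepts the ring-cis geometry first. SeO2 with t-BuOOH gives 14′-hydroxyisocaryophyllene F3, the alkene turning ring-cis in the [2,3]-shift as is usual for trans-cycloalkenes. VO(acac)2 with t-BuOOH gives the cis-epoxy alcohol F4 (either epoxide face converges). PhMe2SiLi opens the epoxide at C5′ with inversion to the β-hydroxysilane F5, and KH-induced syn Peterson elimination inverts the alkene geometry and comes back to the route at 20.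

Step 12 (Diels–Alder) may give ortho/meta regioisomers or exo adducts, and the Lewis acid may start ene or transannular reactions of the exocyclic alkenes. The fallback sets out from 21 and switches to an ionic Diels–Alder reaction. 1,2-Bis(trimethylsilyloxy)ethane with catalytic Me3SiOSO2CF3 at −78 °C gives the dioxolane F6. With 16, catalytic Me3SiOSO2CF3 and 2,6-di-tert-butylpyridine at −78 °C, the derived alkoxyallyl cation adds to the diene with the high ortho and endo preference typical of such cationic dienophiles, giving the acetal adduct F7. Hydrolysis with PPTS in wet acetone comes back to the route at 23.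

**Further compounds**
F1 | step 7 | sulfolene-masked keto ester (SO2 adduct of 12) | CC(C(=O)CC/C(C)=C/CC/C(C)=C/CC1C(C)=CCS1(=O)=O)C(=O)O[C@@H]1C[C@H](C)CC[C@H]1C(C)(C)c1ccccc1
F2 | step 7 | bicyclic sulfolene (SO2 adduct of 13) | O=S1(=O)CC=C(C)C1C[C@H]1C(=C)CC[C@@H]2[C@]1(C)CCC(=O)[C@]2(C)C(=O)O[C@@H]1C[C@H](C)CC[C@H]1C(C)(C)c1ccccc1
F3 | step 10 | 14′-hydroxyisocaryophyllene (ring-cis) | C=C1CC/C=C(/CO)CC[C@@H]2[C@@H]1CC2(C)C
F4 | step 10 | cis-4′,5′-epoxy-14′-hydroxyisocaryophyllene | C=C1CC[C@H]2O[C@@]2(CO)CC[C@@H]2[C@@H]1CC2(C)C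
F5 | step 10 | 5′-(dimethylphenylsilyl)-4′,14′-diol | C=C1CC[C@H]([Si](C)(C)c2ccccc2)[C@](O)(CO)CC[C@@H]2[C@@H]1CC2(C)C
F6 | step 12 | 1,3-dioxolane of 21 | C=C1CC/C=C(\C2OCCO2)CC[C@@H]2[C@@H]1CC2(C)C
F7 | step 12 | dioxolane acetal of 23 | C=C1CC[C@H]2CC=C(C)[C@@H](C[C@H]3C(=C)CC[C@@H]4[C@]3(C)CCC[C@]4(C)CO)[C@]2(C2OCCO2)CC[C@@H]2[C@@H]1CC2(C)C
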